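**Strategy.** The route rests on disconnecting the quinone ring into three fragments. Its two carbonyl carbons (quinone C1 and C4) become a CO ligand and a Fischer carbene carbon; C2=C3 (C2 bearing furan C5) becomes the triple bond of a 2-ethynylfuran; the unsubstituted C5=C6 becomes a vinyl group. A Dötz [3+2+1] benzannulation of a β-silylvinyl(methoxy)carbene chromium complex with the fully elaborated (R)-furyl alkyne, oxidised in the same flask by Ce(IV), closes the carbocycle and delivers the 1,4-dione. Because this ring is monosubstituted, both alkyne-insertion regiochemistries converge on one quinone. The precursor is a furyl alkyne with no six-membered ring; its stereocentre is set earlier by Brown allylation and cross-metathesis.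

Key step: step 7

Remark: in the SMILES of chromium complexes the CO ligands (and η6-bound chromium) are written as dot-separated components, and the carbene carbon carries a C=Cr double bond. The carbinol centre is (R) in every intermediate (O > furyl C > CH2 > H).

**Step 1**
Reactants: 1 furan-3-carbaldehyde
Product: 5 5-iodofuran-3-carbaldehyde, via lithium α-morpholino alkoxide 2 (not isolated), via C5-lithiated alkoxide 3 (not isolated), via 5-iodo alkoxide 4 (not isolated)
Conditions: morpholine, n-BuLi, THF, −78 °C; then 1; s-BuLi, −78 °C; I2, −78 °C → rt; dil. HCl work-up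
Reagents that add atoms: iodine, II
Why: In situ protection of the aldehyde as a non-chelating lithium α-amino alkoxide blocks carbonyl addition and steers the directed lithiation with s-BuLi to the unhindered α-position C5 rather than C2, and iodinolysis followed by hydrolytic work-up returns the aldehyde.

**Step 2**
Reactants: 5 5-iodofuran-3-carbaldehyde
Product: 7 (R)-1-(5-iodofuran-3-yl)but-3-en-1-ol, via diisopinocampheylborinate ester 6 (not isolated)
Conditions: (+)-Ipc2BOMe [from (−)-α-pinene], allylMgBr, Et2O, 0 °C → rt; then 5, −78 °C; then 3 M NaOH, 30% H2O2, rt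
Reagents that add atoms: allylmagnesium bromide, C=CC[Mg]Br (allyl delivered through B-allyldiisopinocampheylborane, C=CCB([C@H]1C[C@H]2C[C@@H]([C@@H]1C)C2(C)C)[C@H]1C[C@H]2C[C@@H]([C@@H]1C)C2(C)C)
Why: Brown asymmetric allylboration through a chair Zimmerman–Traxler transition state, in which the isopinocampheyl groups derived from (−)-α-pinene should direct allyl transfer to the Re face of the aryl-type aldehyde and so set the (R)-carbinol.

**Step 3**
Reactants: 7 (R)-1-(5-iodofuran-3-yl)but-3-en-1-ol
Product: 8 (R)-1-(5-iodofuran-3-yl)-4-methylpent-3-en-1-ol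
Conditions: Grubbs II (5 mol%), 2-methyl-2-butene (excess), CH2Cl2, rt
Reagents that add atoms: 2-methyl-2-butene, CC=C(C)C
Why: Olefin cross-metathesis of the terminal alkene with excess 2-methyl-2-butene should transfer the isopropylidene unit with loss of propene, giving a trisubstituted alkene that is inert to further metathesis and leaving the stereocentre untouched.

**Step 4**
Reactants: 8 (R)-1-(5-iodofuran-3-yl)-4-methylpent-3-en-1-ol
Product: 9 (R)-1-(5-iodofuran-3-yl)-4-methylpent-3-en-1-yl 3-methylbutanoate
Conditions: (iBuCO)2O, Et3N, DMAP (cat.), CH2Cl2, 0 °C → rt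
Reagents that add atoms: 3-methylbutanoic anhydride, CC(C)CC(=O)OC(=O)CC(C)C
Why: DMAP-catalysed O-acylation of the secondary alcohol forms the ester without breaking the C–O bond, so the (R) configuration is retained.

**Step 5**
Reactants: 9 (R)-1-(5-iodofuran-3-yl)-4-methylpent-3-en-1-yl 3-methylbutanoate
Product: 10 (R)-1-(5-ethynylfuran-3-yl)-4-methylpent-3-en-1-yl 3-methylbutanoate
Conditions: HC≡CMgBr, ZnBr2, THF, 0 °C; then 9, Pd(PPh3)4 (5 mol%), THF, 0 °C → rt
Reagents that add atoms: ethynylmagnesium bromide, C#C[Mg]Br (used as ethynylzinc bromide, C#C[Zn]Br)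
Why: Negishi cross-coupling, in which oxidative addition into the 2-furyl C–I bond, transmetallation from the ethynylzinc reagent and reductive elimination give the terminal alkyne directly, the organozinc being unreactive towards the ester.

**Step 6**
Reactants: 11 (E)-(2-bromovinyl)trimethylsilane; 12 hexacarbonylchromium
Product: 15 pentacarbonyl[(E)-1-methoxy-3-(trimethylsilyl)prop-2-en-1-ylidene]chromium(0), via (E)-2-(trimethylsilyl)vinyllithium 13 (not isolated), via lithium acylchromate 14 (not isolated)
Conditions: t-BuLi (2 equiv), Et2O, −78 °C; then Cr(CO)6, Et2O, 0 °C → rt; then Me3OBF4, CH2Cl2, 0 °C → rt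
Reagents that add atoms: trimethyloxonium tetrafluoroborate, C[O+](C)C.F[B-](F)(F)F
Why: Fischer carbene synthesis, in which Br/Li exchange with retention of the E geometry, addition of the vinyllithium to a CO ligand and O-methylation of the resulting acylchromate give the alkoxycarbene complex.

**Step 7**
Reactants: 10 (R)-1-(5-ethynylfuran-3-yl)-4-methylpent-3-en-1-yl 3-methylbutanoate; 15 pentacarbonyl[(E)-1-methoxy-3-(trimethylsilyl)prop-2-en-1-ylidene]chromium(0) (1.5 equiv)
Product: 17 (R)-1-[5-(3,6-dioxocyclohexa-1,4-dien-1-yl)furan-3-yl]-4-methylpent-3-en-1-yl 3-methylbutanoate, via arene chromium tricarbonyl complex 16 (not isolated)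
Conditions: THF (0.05 M, degassed), 50 °C, Ar; then CAN (7 equiv), MeCN–H2O, 0 °C
Reagents that add atoms: water, O
Why: Thermal CO loss from 15, alkyne insertion into the Cr=C bond, CO insertion to an η4-vinylketene and electrocyclisation onto the β-silylvinyl terminus give a chromium-bound 6-silylcyclohexa-2,4-dienone, which aromatises by C→O 1,3-silyl shift to the silyl aryl ether complex 16; Ce(IV) then removes chromium, cleaves the O–Si bond and oxidises the 4-methoxyphenol-level arene to the quinone, water supplying the C4 oxygen as methanol leaves. The closest known reaction is the Dötz benzannulation of alkenyl(alkoxy)carbene chromium complexes with alkynes followed by oxidative work-up, β-silylvinyl complexes being used as stand-ins for the polymerisation-prone parent vinyl complex. The six-membered carbocycle is assembled in a formal [3+2+1] manner, the ring-closing bond (CO carbon to vinyl β-carbon) arising from a thermally allowed disrotatory 6π-electrocyclisation of the metal-bound dienylketene. No stereocentre is formed, and the remote (R)-carbinol ester should be unaffected by the neutral thermal stage and the brief cold oxidation. The step needs chemoselective insertion of the terminal alkyne in preference to the trisubstituted alkene and the furan, which the much higher reactivity of alkynes towards Fischer carbenes should secure, and aromatisation by silyl rather than hydrogen migration. Regioselectivity of alkyne insertion is not required, because the ring carries a single substituent and both orientations give the same 2-substituted quinone after oxidation.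

**Compound list**
1 | furan-3-carbaldehyde | O=Cc1ccoc1 | starting material
2 | lithium (furan-3-yl)(morpholin-4-yl)methanolate | [Li]OC(N1CCOCC1)c1ccoc1 | intermediate
3 | lithium (5-lithiofuran-3-yl)(morpholin-4-yl)methanolate | [Li]OC(N1CCOCC1)c1coc([Li])c1 | intermediate
4 | lithium (5-iodofuran-3-yl)(morpholin-4-yl)methanolate | [Li]OC(N1CCOCC1)c1coc(I)c1 | intermediate
5 | 5-iodofuran-3-carbaldehyde | O=Cc1coc(I)c1 | intermediate
6 | (R)-1-(5-iodofuran-3-yl)but-3-en-1-yl diisopinocampheylborinate | C=CC[C@@H](OB([C@H]1C[C@H]2C[C@@H]([C@@H]1C)C2(C)C)[C@H]1C[C@H]2C[C@@H]([C@@H]1C)C2(C)C)c1coc(I)c1 | intermediate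
7 | (R)-1-(5-iodofuran-3-yl)but-3-en-1-ol | C=CC[C@@H](O)c1coc(I)c1 | intermediate
8 | (R)-1-(5-iodofuran-3-yl)-4-methylpent-3-en-1-ol | CC(C)=CC[C@@H](O)c1coc(I)c1 | intermediate
9 | (R)-1-(5-iodofuran-3-yl)-4-methylpent-3-en-1-yl 3-methylbutanoate | CC(C)=CC[C@@H](OC(=O)CC(C)C)c1coc(I)c1 | intermediate
10 | (R)-1-(5-ethynylfuran-3-yl)-4-methylpent-3-en-1-yl 3-methylbutanoate | CC(C)=CC[C@@H](OC(=O)CC(C)C)c1coc(C#C)c1 | intermediate
11 | (E)-(2-bromovinyl)trimethylsilane | Br/C=C/[Si](C)(C)C | starting material
12 | hexacarbonylchromium | [Cr].[C-]#[O+].[C-]#[O+].[C-]#[O+].[C-]#[O+].[C-]#[O+].[C-]#[O+] | starting material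
13 | (E)-2-(trimethylsilyl)vinyllithium | [Li]/C=C/[Si](C)(C)C | intermediate
14 | lithium pentacarbonyl[(E)-3-(trimethylsilyl)acryloyl]chromate | [Li+].[O-]C(=[Cr])/C=C/[Si](C)(C)C.[C-]#[O+].[C-]#[O+].[C-]#[O+].[C-]#[O+].[C-]#[O+] | intermediate
15 | pentacarbonyl[(E)-1-methoxy-3-(trimethylsilyl)prop-2-en-1-ylidene]chromium(0) | COC(=[Cr])/C=C/[Si](C)(C)C.[C-]#[O+].[C-]#[O+].[C-]#[O+].[C-]#[O+].[C-]#[O+] | intermediate
16 | tricarbonyl(η6-arene)chromium complex of (R)-1-{5-[5-methoxy-2-(trimethylsilyloxy)phenyl]furan-3-yl}-4-methylpent-3-en-1-yl 3-methylbutanoate | CC(C)=CC[C@@H](OC(=O)CC(C)C)c1coc(-c2cc(OC)ccc2O[Si](C)(C)C)c1.[Cr].[C-]#[O+].[C-]#[O+].[C-]#[O+] | intermediate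
17 | (R)-1-[5-(3,6-dioxocyclohexa-1,4-dien-1-yl)furan-3-yl]-4-methylpent-3-en-1-yl 3-methylbutanoate | CC(C)=CC[C@@H](OC(=O)CC(C)C)c1coc(C2=CC(=O)C=CC2=O)c1 | target

**Step count.** Total: 7 steps. Longest linear sequence: 6 steps (1 → 5 → 7 → 8 → 9 → 10 → 17); step 6 prepares the carbene complex in a side branch.

**Steps most likely to fail**

1. Step 7 (key step). Possible failures are alkyne oligomerisation or double alkyne incorporation competing with CO insertion, aromatisation by hydrogen instead of silyl migration, and oxidative degradation of the furan or the prenyl group by Ce(IV) during the one-pot work-up. The fallback sets out from 10 and 15 and returns at 17. It replaces the one-pot single-electron oxidation by a stepwise sequence through a metal-free phenol and a two-electron hypervalent-iodine oxidation. The benzannulation is run as before, but the crude complex 16 is decomplexed by air and light in MeCN and desilylated with TBAF/AcOH in THF at 0 °C. This should give the isolable (R)-1-[5-(2-hydroxy-5-methoxyphenyl)furan-3-yl]-4-methylpent-3-en-1-yl 3-methylbutanoate F1. Oxidation of F1 with PhI(OAc)2 in MeOH at 0 °C should give the quinone monoketal (R)-1-[5-(3,3-dimethoxy-6-oxocyclohexa-1,4-dien-1-yl)furan-3-yl]-4-methylpent-3-en-1-yl 3-methylbutanoate F2. Hydrolysis of F2 with dilute aqueous oxalic acid in THF then releases 17.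

2. Step 5. Possible failures are a second coupling at the free alkyne terminus, homocoupling to a diyne, and decomposition of the electron-rich terminal ethynylfuran during isolation. The fallback sets out from 9 and returns at 10. Sonogashira coupling of 9 with trimethylsilylacetylene (PdCl2(PPh3)2, CuI, Et3N, THF, rt) should give the storable (R)-4-methyl-1-{5-[(trimethylsilyl)ethynyl]furan-3-yl}pent-3-en-1-yl 3-methylbutanoate F3. Desilylation of F3 with TBAF buffered by AcOH in THF at 0 °C, conditions that spare the ester, gives 10 immediately before use.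

3. Step 3. Possible failures are stalling of the metathesis through catalyst deactivation, homodimerisation of the homoallylic alcohol, and alkene isomerisation. The fallback sets out from 5 and returns at 8; it builds the prenyl chain directly and sets the stereocentre by reduction instead of allylation. α-Selective addition of prenylbarium chloride (prenyl chloride, activated Ba, THF, −78 °C) to 5 should give racemic 1-(5-iodofuran-3-yl)-4-methylpent-3-en-1-ol F4. Dess–Martin oxidation (NaHCO3, CH2Cl2, 0 °C) of F4 gives 1-(5-iodofuran-3-yl)-4-methylpent-3-en-1-one F5. Reduction of F5 with (+)-DIP-Cl [from (−)-α-pinene] in THF at −25 °C, with the furyl group acting as the large substituent, should give (R)-8.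

**Further compounds**
F1 | step 7 | (R)-1-[5-(2-hydroxy-5-methoxyphenyl)furan-3-yl]-4-methylpent-3-en-1-yl 3-methylbutanoate | CC(C)=CC[C@@H](OC(=O)CC(C)C)c1coc(-c2cc(OC)ccc2O)c1
F2 | step 7 | (R)-1-[5-(3,3-dimethoxy-6-oxocyclohexa-1,4-dien-1-yl)furan-3-yl]-4-methylpent-3-en-1-yl 3-methylbutanoate | CC(C)=CC[C@@H](OC(=O)CC(C)C)c1coc(C2=CC(OC)(OC)C=CC2=O)c1
F3 | step 5 | (R)-4-methyl-1-{5-[(trimethylsilyl)ethynyl]furan-3-yl}pent-3-en-1-yl 3-methylbutanoate | CC(C)=CC[C@@H](OC(=O)CC(C)C)c1coc(C#C[Si](C)(C)C)c1
F4 | step 3 | rac-1-(5-iodofuran-3-yl)-4-methylpent-3-en-1-ol | CC(C)=CCC(O)c1coc(I)c1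
F5 | step 3 | 1-(5-iodofuran-3-yl)-4-methylpent-3-en-1-one | CC(C)=CCC(=O)c1coc(I)c1
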